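Compare these flasks in moles of D per litre before taking any percent.

| setting | north-east | south-west | midnight | winter |
|---|---|---|---|---|
| X | 0.050 M | 0.050 M | 0.012 M | 0.050 M |
| J | 0.125 M (in portions, 2) | 0.25 M (in portions, 2) | 0.125 M (in portions, 2) | 0.125 M (in portions, 2) |
| E | 0.15 M | 0.10 M | 0.100 M | 0.100 M |
| temperature | 5 °C | 5 °C |  |  |
| remark | run made earlier; portions every 5.0 min | run made earlier; portions every 5.0 min | at 5 °C throughout; the portions of J follow each other after 5.0 min, the first at the start | at 5 °C until 50 min, from then on at 35 °C; the portions of J follow each other after 5.0 min, the first at the start |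
| time |  |  | 2.5 h | 2.5 h |

- north-east (time / min: D / %): 25.0: 0.2; 50.0: 1.3; 60.0: 2.0; 90.0: 2.4
- south-west (time / min: D / %): 8.00: 0.7; 15.0: 0.6; 40.0: 2.8; 90.0: 8.8

(scatter of a reading: 0.5 percentage points)

- given per volume of solution although it is solid: X
- the numbers in the tables scatter with a standard deviation of 0.5 percentage points
- at the start none of X is in solution
- what has only dissolved of X counts as not reacted
- the earlier runs do not show what temperature does; that part of a forecast is a guess

- which one finishes higher in amount of D, in percent of the X charged ("neither" within 2 percentage points) (midnight / winter / neither)
- amount of D at the end, in percent of the X charged, midnight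
- amount of D at the end, in percent of the X charged, winter

A percent is that molar D divided by the X charged. North-east, with the same J as the two new flasks but more E, reads 0.00120 M of D at 90.0 min, and stretched evenly over 2.5 h this gives an estimate of 0.00200 M. The reckoning here supposes that solid X stays in plenty, so that molar D does not follow the X charged. That gives midnight 16.7%, and winter, were it held at 5 °C, 4.00%.

One number then reads the contest. The charge ratio 4.17, winter's X over midnight's X, is the break-even gain: the factor by which heating must multiply winter's molar D to draw level with midnight. Under that supposition, and apart from the margin, winter finishes higher above it and midnight below it. The earlier runs show nothing of temperature, so the reckoning commits to midnight's figure and leaves the heat gain open.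

The forecast gives 9% for midnight and, on a “guessed tenfold speed-up”, 35% for winter, with winter higher. Its midnight stands lower than the reckoning here.

The flasks give 24.7% for midnight and 18.0% for winter, so midnight finishes higher.

    2 Z → Q (k = 0.0930 M⁻¹ min⁻¹, Ea = 51.0 kJ mol⁻¹)
    Z + J → D (k = 0.270 M⁻¹ min⁻¹, Ea = 62.0 kJ mol⁻¹)
    X ⇌ Z, rate k3*(cs3 - [Z]) while solid is left; crystals form when [Z] > cs3 (solubility = 2.10 mM, k = 0.0670 min⁻¹)
    E + J → G (k = 0.360 M⁻¹ min⁻¹, Ea = 56.0 kJ mol⁻¹)
    (constants at 5 °C)

Winter stays low because of the low solubility of Z, the dissolved form of X: without that cap winter reaches 70.1%. Winter's charge held at 5 °C gives 5.92%, so midnight stands 4.17 times above it, which is the charge ratio 4.17 again. Heating lifts winter by a factor of 3.05, less than that ratio. With the difference in temperature programme taken away, midnight's charge put through winter's heating holds 75.2%, which is 4.17 times winter's percent.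

The numbers in the tables come from a simulation for substances that don't exist; scatter was added.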